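Ring A is disconnected (labdane numbering) across its unfunctionalised C1–C2 edge, which lies between quaternary C10 and the C4 gem-dimethyl carbon. Ring-closing metathesis of a vinyl group on C10 with an allyl group on C4, held trans on a preformed ring B cyclohexanone, followed in the same flask by ruthenium-hydride hydrogenation, should deliver the saturated trans-decalin in one operation. The diene derives from (1R,5R)-verbenone, which supplies ring B, C20 and C4: cross-coupling attaches the (S)-citronellol-derived side chain at C9, cuprate addition anti to the bridge sets C10, kinetic protonation sets C9, and radical scission of the strained cyclobutane with allyl transfer unmasks ring B. Triflate carbonylation adds C17.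

Key step: step 8

Remark: atoms carry labdane numbers throughout (verbenone C2, C3, C4, C5, C6, C7, C1 become C8, C9, C10, C5, C4, C6, C7); (1R,5R)-(+)-verbenone and (S)-(−)-citronellol are taken as commercial, enantiopure chiral-pool materials.

Step 1
Reactants: 1 (S)-citronellol
Product: 2 (S)-citronellyl acetate
Conditions: Ac2O, pyridine, DMAP (cat.), CH2Cl2, 0 °C to rt
Reagents that add atoms: acetic anhydride CC(=O)OC(C)=O
Why: DMAP-catalysed O-acylation of the primary alcohol installs the C15 acetate of the target at the outset and leaves the chiral-pool C13 stereocentre untouched.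

Step 2
Reactants: 2 (S)-citronellyl acetate
Product: 3 (4S)-6-acetoxy-4-methylhexanoic acid
Conditions: RuCl3·xH2O (2 mol %), NaIO4 (4 equiv), EtOAc/MeCN/H2O, rt
Reagents that add atoms: sodium periodate [Na+].[O-]I(=O)(=O)=O; water O
Why: RuO4-mediated oxidative cleavage (catalytic RuCl3 reoxidised by periodate) of the trisubstituted olefin should give the carboxylic acid and acetone directly, the acetate and the remote stereocentre being inert.

Step 3
Reactants: 3 (4S)-6-acetoxy-4-methylhexanoic acid
Product: 4 (3R)-5-iodo-3-methylpentyl acetate
Conditions: PhI(OAc)2, I2, cyclohexane, hν (tungsten lamp), reflux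
Reagents that add atoms: iodine [I][I]
Why: Hunsdiecker-type iododecarboxylation through the acyl hypoiodite (O–I homolysis, loss of CO2, iodine transfer to the primary radical) should excise the carboxyl carbon and leave the five-carbon C11–C15 unit as a primary iodide; the stereocentre is not involved, and its descriptor changes from S to R only through CIP priorities.

Step 4
Reactants: 5 (1R,5R)-verbenone
Product: 6 3-iodoverbenone
Conditions: I2, pyridine, CH2Cl2, 0 °C to rt
Reagents that add atoms: iodine [I][I]
Why: α-Iodination of the enone by the pyridine-mediated addition–iodination–elimination sequence (Baylis–Hillman-type) should place iodine on the only vinylic C–H, the future C9, the bridgehead α-position being unable to enolise.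

Step 5
Reactants: 4 (3R)-5-iodo-3-methylpentyl acetate; 6 3-iodoverbenone
Product: 8 3-[(3S)-5-acetoxy-3-methylpentyl]verbenone, via alkylzinc iodide 7 (not isolated)
Conditions: 4, Zn dust (activated with TMSCl/BrCH2CH2Br), LiCl, THF, 40 °C; then 6, Pd2(dba)3 (2.5 mol %), tri(2-furyl)phosphine (10 mol %), THF/NMP, rt to 50 °C
Reagents that add atoms: zinc [Zn] (retained only in 7)
Why: Negishi coupling of the ester-tolerant primary alkylzinc iodide with the α-iodoenone should forge the C9–C11 bond, since oxidative addition into the vinylic C–I bond, transmetalation and reductive elimination outrun β-hydride elimination with the furylphosphine ligand; no stereocentre is touched.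

Step 6
Reactants: 8 3-[(3S)-5-acetoxy-3-methylpentyl]verbenone
Product: 10 3-[(3S)-5-acetoxy-3-methylpentyl]-4-vinyl-cis-verbanone (vinyl anti to the CMe2 bridge; side chain syn to it), via silyl enol ether 9 (not isolated)
Conditions: vinylMgBr (3 equiv), CuBr·SMe2 (1.5 equiv), THF, −78 °C; then 8, TMSCl (3 equiv), −78 to −30 °C; then 1 M HCl, THF, 0 °C
Reagents that add atoms: vinylmagnesium bromide C=C[Mg]Br; chlorotrimethylsilane C[Si](C)(C)Cl (silyl group only in 9)
Why: TMSCl-accelerated organocuprate conjugate addition should deliver vinyl to C10 from the face anti to the CMe2 bridge, as additions to the verbenone bridge do, which makes C1 trans to C4 on ring B; kinetic C-protonation of the silyl enol ether from the same open face then sets C9 with 9α-H (side chain cis to the C10 methyl, trans to vinyl), the less stable epimer in the bicycle, so base is avoided until the cyclobutane is opened.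

Step 7
Reactants: 10 3-[(3S)-5-acetoxy-3-methylpentyl]-4-vinyl-cis-verbanone
Product: 12 3-methyl-5-[2-methyl-3-(2-methylpent-4-en-2-yl)-6-oxo-2-vinylcyclohexyl]pentyl acetate, via tributylstannyl enolate 11 (not isolated)
Conditions: allylSnBu3 (5 equiv), AIBN (0.3 equiv in portions), PhH (0.5 M), 80 °C; then aqueous work-up
Reagents that add atoms: allyltributylstannane C=CC[Sn](CCCC)(CCCC)CCCC
Why: Proposed new method: Bu3Sn• adds reversibly to the ketone oxygen to give an O-stannyl ketyl whose carbon radical sits beside the cyclobutane, β-scission of the C7–C4 bond releases about 26 kcal/mol of ring strain and gives the tertiary C4 radical and the 7-ene tin enolate (the C7–C6 alternative would give a primary radical), the tertiary radical adds to allyltributylstannane and expels Bu3Sn• to carry the chain (Keck-type allyl transfer), and hydrolysis of the tin enolate returns the C8 ketone without touching C5, C9 or C10; the closest known reaction types are the O-stannyl-ketyl scission–allylation of cyclopropyl ketones with allylstannanes, the ketyl-induced (SmI2 or dissolving-metal) cyclobutane opening of pinane ketones, and the ring opening of pinan-2-yl radicals used as a radical clock.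

Step 8
Reactants: 12 3-methyl-5-[2-methyl-3-(2-methylpent-4-en-2-yl)-6-oxo-2-vinylcyclohexyl]pentyl acetate
Product: 14 15-acetoxy-17-norlabdan-8-one, via cyclohexene 13 (not isolated)
Conditions: second-generation Grubbs catalyst (SIMes)(PCy3)Cl2Ru=CHPh (5 mol %), ClCH2CH2Cl (0.005 M), 50 °C; then H2 (5 bar), 60 °C, same flask
Reagents that add atoms: none
Why: The ruthenium benzylidene exchanges onto the unhindered allyl terminus, adds intramolecularly to the C10 vinyl group through a ruthenacyclobutane and cycloreverts to the C1=C2 olefin of 13 with loss of ethene, and under H2 the same ruthenium charge becomes a hydride catalyst that saturates it to the C1–C2 single bond. The closest known reaction type is ring-closing metathesis to cyclohexenes with allylic quaternary carbons, run as a one-pot metathesis–hydrogenation sequence with a single ruthenium precatalyst. Ring A closes as a six-membered carbocycle by head-to-head union of the two terminal olefins (no regiochemical alternative), and it is trans-fused because the vinyl group on C10 and the C4 chain on C5 are already trans on ring B. No stereocentre is created; C5, C9, C10 and C13 are carried through unchanged. The step needs cyclisation to beat acyclic diene oligomerisation and allyl-to-propenyl isomerisation, and olefin hydrogenation to spare the C8 ketone and the acetate; the gem-dimethyl group at C4 (Thorpe–Ingold effect), the diequatorial placement of the two olefin arms, high dilution and base-free hydrogenation should secure this.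

Step 9
Reactants: 14 15-acetoxy-17-norlabdan-8-one
Product: 15 15-acetoxy-17-norlabd-7-en-8-yl trifluoromethanesulfonate
Conditions: KN(SiMe3)2 (1.05 equiv), THF, −78 °C; then PhNTf2, −78 to 0 °C; aqueous NH4Cl work-up
Reagents that add atoms: N-phenylbis(trifluoromethanesulfonimide) O=S(=O)(N(c1ccccc1)S(=O)(=O)C(F)(F)F)C(F)(F)F
Why: Kinetic enolate formation should remove a proton from the open C7 methylene and not from the C9 methine flanked by quaternary C10 (and far faster than from the acetate), so O-sulfonylation gives the 7-ene enol triflate regioselectively with C9 untouched.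

Step 10
Reactants: 15 15-acetoxy-17-norlabd-7-en-8-yl trifluoromethanesulfonate
Product: 16 15-acetoxylabd-7-en-17-oic acid (target)
Conditions: Pd(OAc)2 (5 mol %), PPh3 (10 mol %), CO (1 atm), KOAc (4 equiv), DMF/H2O (20:1), 60 °C; then dilute HCl work-up
Reagents that add atoms: carbon monoxide [C-]#[O+]; water O
Why: Palladium-catalysed hydroxycarbonylation of the enol triflate (oxidative addition to zerovalent palladium, CO insertion, capture of the acylpalladium by acetate and water) should give the conjugated 7-ene-17-carboxylic acid directly, the acetate buffer being too mild to cleave the C15 acetate, move the double bond or epimerise C9.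

Compound list

1 | (S)-(−)-citronellol, (3S)-3,7-dimethyloct-6-en-1-ol | OCC[C@@H](C)CCC=C(C)C | starting material
2 | (S)-citronellyl acetate | CC(=O)OCC[C@@H](C)CCC=C(C)C | intermediate
3 | (4S)-6-acetoxy-4-methylhexanoic acid | CC(=O)OCC[C@@H](C)CCC(=O)O | intermediate
4 | (3R)-5-iodo-3-methylpentyl acetate | CC(=O)OCC[C@@H](C)CCI | intermediate
5 | (1R,5R)-(+)-verbenone, 4,6,6-trimethylbicyclo[3.1.1]hept-3-en-2-one | CC1=CC(=O)[C@@H]2C[C@H]1C2(C)C | starting material
6 | 3-iodoverbenone (skeleton and absolute configuration of 5, iodine on the α-vinylic carbon) | CC1=C(I)C(=O)[C@@H]2C[C@H]1C2(C)C | intermediate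
7 | [(3R)-5-acetoxy-3-methylpentyl]zinc iodide (not isolated) | CC(=O)OCC[C@@H](C)CC[Zn]I | intermediate
8 | 3-[(3S)-5-acetoxy-3-methylpentyl]verbenone | CC(=O)OCC[C@@H](C)CCC1=C(C)[C@H]2C[C@@H](C1=O)C2(C)C | intermediate
9 | trimethylsilyl enol ether of 10 (C8–O–Si, C8=C9; vinyl on C10 anti to the CMe2 bridge; not isolated) | CC(=O)OCC[C@@H](C)CCC1=C(O[Si](C)(C)C)[C@@H]2C[C@@H](C2(C)C)[C@]1(C)C=C | intermediate
10 | 3-[(3S)-5-acetoxy-3-methylpentyl]-4-vinyl-cis-verbanone: 4-vinyl anti to the CMe2 bridge, 4-methyl and 3-side chain syn to the bridge (side chain cis to methyl, trans to vinyl) | CC(=O)OCC[C@@H](C)CC[C@H]1C(=O)[C@@H]2C[C@@H](C2(C)C)[C@]1(C)C=C | intermediate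
11 | tributylstannyl 7-ene enolate of 12 (not isolated) | CC(=O)OCC[C@@H](C)CC[C@H]1C(O[Sn](CCCC)(CCCC)CCCC)=CC[C@@H](C(C)(C)CC=C)[C@]1(C)C=C | intermediate
12 | (3S)-3-methyl-5-[2-methyl-3-(2-methylpent-4-en-2-yl)-6-oxo-2-vinylcyclohexyl]pentyl acetate; on the ring the side chain is cis to the methyl, and the vinyl is trans to both the side chain and the 2-methylpent-4-en-2-yl group (5α-H, 9α-H, 10β-CH3) | CC(=O)OCC[C@@H](C)CC[C@H]1C(=O)CC[C@@H](C(C)(C)CC=C)[C@]1(C)C=C | intermediate
13 | 15-acetoxy-17-norlabd-1-en-8-one (5α-H, 9α-H, 10β-CH3, 13S; not isolated) | CC(=O)OCC[C@@H](C)CC[C@H]1C(=O)CC[C@H]2C(C)(C)CC=C[C@]12C | intermediate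
14 | 15-acetoxy-17-norlabdan-8-one (trans-decalin; 5α-H, 9α-H, 10β-CH3, 13S) | CC(=O)OCC[C@@H](C)CC[C@H]1C(=O)CC[C@H]2C(C)(C)CCC[C@]12C | intermediate
15 | 15-acetoxy-17-norlabd-7-en-8-yl trifluoromethanesulfonate | CC(=O)OCC[C@@H](C)CC[C@H]1C(OS(=O)(=O)C(F)(F)F)=CC[C@H]2C(C)(C)CCC[C@]12C | intermediate
16 | 15-acetoxylabd-7-en-17-oic acid (5α-H, 9α-H, 10β-CH3, 13S), CNP0412535.1 | CC(=O)OCC[C@@H](C)CC[C@H]1C(C(=O)O)=CC[C@H]2C(C)(C)CCC[C@]12C | target

Total step count: 10. Longest linear sequence: 9 steps (steps 1, 2, 3, 5, 6, 7, 8, 9, 10 from 1); step 4 is the one-step side branch from 5.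

Steps most likely to fail

Step 7 (Proposed new method). The chain may stall because addition of the tin radical to the hindered ketone oxygen is slow. The tertiary radical may be lost by hydrogen abstraction before allyl transfer. The weakly basic tin enolate may also epimerise the strained C9 centre of unreacted 10. Fallback with known chemistry: setting out from 10, Lewis-acid scission of the cyclobutane with trimethylsilyl iodide (TMSCl/NaI, MeCN, −20 °C; ionisation of the C7–C4 bond as in the known opening of pinane-type cyclobutyl ketones) and aqueous work-up would give the tertiary iodide 5-[3-(2-iodopropan-2-yl)-2-methyl-6-oxo-2-vinylcyclohexyl]-3-methylpentyl acetate F1. Keck allylation of the tertiary iodide F1 (allylSnBu3, AIBN, PhH, 80 °C) would then replace iodine by allyl and come back to the route at 12.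

Step 6. Conjugate addition may be too slow at the tetrasubstituted, bridge-flanked enone, so that 1,2-addition or attack on the acetate takes over, and protonation may lose facial selectivity. Fallback: setting out from 5, the same vinyl cuprate with TMSCl would add to unsubstituted verbenone (a far more reactive trisubstituted enone) to give the silyl enol ether of 4-vinyl-cis-verbanone F2. MeLi would release the lithium enolate, and alkylation with iodide 4 (THF/HMPA) from the face anti to the bridge would give the C9 epimer of 10 F3. Complete deprotonation of this epimer with excess LiN(iPr)2 (the bridgehead side cannot enolise) and kinetic protonation with AcOH at −78 °C from the open face would invert C9 and come back to the route at 10. This path also bypasses steps 4 and 5.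

Step 5. Oxidative addition or transmetalation may be sluggish at the hindered α-iodoenone, with protodezincation of 7 or reduction of 6 as the competing processes. Fallback: setting out from 5, γ-deprotonation with LiN(iPr)2 (THF/DMPU, −78 °C) would give the extended dienolate, which should be alkylated at the α-carbon by iodide 4 to give the deconjugated exocyclic-methylene ketone F4. Isomerisation of this ketone into conjugation with DBU (PhMe, rt) would come back to the route at 8.

Further compounds
F1 | step 7 | (3S)-5-[3-(2-iodopropan-2-yl)-2-methyl-6-oxo-2-vinylcyclohexyl]-3-methylpentyl acetate (ring configuration as in 12) | CC(=O)OCC[C@@H](C)CC[C@H]1C(=O)CC[C@@H](C(C)(C)I)[C@]1(C)C=C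
F2 | step 6 | trimethylsilyl enol ether of 4-vinyl-cis-verbanone (vinyl anti to the CMe2 bridge) | C=C[C@]1(C)C=C(O[Si](C)(C)C)[C@@H]2C[C@H]1C2(C)C
F3 | step 6 | C9 epimer of 10 (side chain anti to the CMe2 bridge, cis to vinyl) | CC(=O)OCC[C@@H](C)CC[C@@H]1C(=O)[C@@H]2C[C@@H](C2(C)C)[C@]1(C)C=C
F4 | step 5 | 3-[(3S)-5-acetoxy-3-methylpentyl]-6,6-dimethyl-4-methylenebicyclo[3.1.1]heptan-2-one (side chain anti to the bridge) | CC(=O)OCC[C@@H](C)CC[C@H]1C(=C)[C@H]2C[C@@H](C1=O)C2(C)C
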